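**Retrosynthetic overview**

1. The plan rests on C3 and C4 of ring C. The C3 carbinol and the C4 ketone are neighbouring oxidised carbons that can be read as the cis C3=C4 olefin of a 2-phenyl-2H-chromene, so C2 is the only stereocentre needed before ring closure.
2. C3–OH/C4=O ⇒ chromene 16 (epoxidation anti to phenyl, then Kornblum-type oxidative opening). C3=C4 ⇒ ring-closing metathesis of diene 15. O1–C2 ⇒ iridium-catalysed branched-selective allylic etherification of vinylphenol 13 with cinnamyl methyl carbonate.
3. The hexasubstituted ring A comes from 2,4,6-trihydroxybenzaldehyde. Hydrogen-bond-controlled bis-MOM protection singles out O1, Dakin oxidation and methylation turn the formyl carbon into C8–OMe, directed metalation places prenyl at C6, and ortho-formylation/Wittig reaction places vinyl at C4a.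
4. Ring order: ring A and the phenyl ring are bought; ring C is the only ring formed, in step 10.

Key step: step 10

Assumption: flavonoid numbering (O1, C2–C4, C4a, C5–C8, C8a) is used. The (Sa,S,S)-phosphoramidite is taken to give the (S)-1-phenylallyl aryl ether and the (S,S)-salen manganese chloride to epoxidise the chromene face anti to phenyl, following the usual sense of induction of these catalysts; if either sense proves opposite, the enantiomeric ligand is used.

**Step 1**
Reactants: 1 2,4,6-trihydroxybenzaldehyde
Product: 2 2-hydroxy-4,6-bis(methoxymethoxy)benzaldehyde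
Conditions: MOMCl (2.2 equiv), iPr2NEt, CH2Cl2, 0 °C to rt
Reagents that add atoms: chloromethyl methyl ether, COCCl
Why: Williamson-type acetalisation of the two more reactive phenols; the ortho hydroxyl that is hydrogen-bonded to the formyl group should stay free, which marks it as the future O1.

**Step 2**
Reactants: 2 2-hydroxy-4,6-bis(methoxymethoxy)benzaldehyde
Product: 3 2-(benzyloxy)-4,6-bis(methoxymethoxy)benzaldehyde
Conditions: BnBr, K2CO3, DMF, 50 °C
Reagents that add atoms: benzyl bromide, BrCc1ccccc1
Why: Williamson etherification of the remaining chelated phenol gives O1 a group that cannot migrate to a neighbouring oxygen and is orthogonal to the MOM ethers.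

**Step 3**
Reactants: 3 2-(benzyloxy)-4,6-bis(methoxymethoxy)benzaldehyde
Product: 5 2-(benzyloxy)-4,6-bis(methoxymethoxy)phenol, via aryl formate 4 (not isolated)
Conditions: mCPBA, CH2Cl2, 0 °C to rt; then K2CO3 (cat.), MeOH, 0 °C
Reagents that add atoms: 3-chloroperoxybenzoic acid, OOC(=O)c1cccc(Cl)c1
Why: Dakin-type Baeyer–Villiger oxidation in which the electron-rich 2,4,6-trioxygenated aryl group migrates to oxygen, and methanolysis of the resulting formate frees the phenol that becomes the C8 oxygen.

**Step 4**
Reactants: 5 2-(benzyloxy)-4,6-bis(methoxymethoxy)phenol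
Product: 6 1-(benzyloxy)-2-methoxy-3,5-bis(methoxymethoxy)benzene
Conditions: MeI, K2CO3, acetone, reflux
Reagents that add atoms: iodomethane, CI
Why: Williamson methylation of the only free phenol fixes the C8 methoxy group between O1 and O7.

**Step 5**
Reactants: 6 1-(benzyloxy)-2-methoxy-3,5-bis(methoxymethoxy)benzene; 7 prenyl bromide
Product: 10 1-(benzyloxy)-2-methoxy-3,5-bis(methoxymethoxy)-4-(3-methylbut-2-en-1-yl)benzene, via aryllithium 8 (not isolated), via arylcopper 9 (not isolated)
Conditions: n-BuLi, THF, 0 °C; CuBr·SMe2, −40 °C; then 7, −40 °C to rt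
Reagents that add atoms: none
Why: Directed ortho-metalation should take place at the C–H flanked by two MOM ethers, whose acetal oxygens both chelate lithium, in preference to the C–H that has one MOM neighbour and a benzyloxy group buttressed by the adjacent methoxy, and the arylcopper then alkylates prenyl bromide at its primary carbon (SN2).

**Step 6**
Reactants: 10 1-(benzyloxy)-2-methoxy-3,5-bis(methoxymethoxy)-4-(3-methylbut-2-en-1-yl)benzene
Product: 11 2-methoxy-3,5-bis(methoxymethoxy)-4-(3-methylbut-2-en-1-yl)phenol
Conditions: Na, NH3(l), THF, −78 °C, short contact; NH4Cl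
Reagents that add atoms: none
Why: Dissolving-metal (Birch-type) cleavage of the benzyl aryl ether by electron transfer should spare the isolated trisubstituted olefin, the MOM acetals and the very electron-rich arene, whereas catalytic hydrogenolysis would endanger the prenyl olefin.

**Step 7**
Reactants: 11 2-methoxy-3,5-bis(methoxymethoxy)-4-(3-methylbut-2-en-1-yl)phenol
Product: 12 2-hydroxy-3-methoxy-4,6-bis(methoxymethoxy)-5-(3-methylbut-2-en-1-yl)benzaldehyde
Conditions: MgCl2, Et3N, (CH2O)n, MeCN, 70 °C; NH4Cl work-up
Reagents that add atoms: paraformaldehyde (formaldehyde), C=O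
Why: Magnesium-phenoxide-directed ortho-formylation (Casnati–Skattebøl reaction) delivers formaldehyde within the chelate to the only free ring position, which is ortho to the phenol, a second formaldehyde oxidises the hydroxymethyl intermediate, and the basic medium spares the MOM ethers.

**Step 8**
Reactants: 12 2-hydroxy-3-methoxy-4,6-bis(methoxymethoxy)-5-(3-methylbut-2-en-1-yl)benzaldehyde
Product: 13 2-ethenyl-6-methoxy-3,5-bis(methoxymethoxy)-4-(3-methylbut-2-en-1-yl)phenol
Conditions: Ph3PCH3Br (3 equiv), KOtBu (3 equiv), THF, 0 °C to rt; used without storage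
Reagents that add atoms: methyltriphenylphosphonium bromide, C[P+](c1ccccc1)(c1ccccc1)c1ccccc1.[Br-]
Why: Wittig methylenation with excess ylide, the first equivalent of base turning the phenol into its phenoxide, is the established way from salicylaldehydes to 2-vinylphenols.

**Step 9**
Reactants: 13 2-ethenyl-6-methoxy-3,5-bis(methoxymethoxy)-4-(3-methylbut-2-en-1-yl)phenol; 14 (E)-cinnamyl methyl carbonate
Product: 15 (1S)-1-phenylprop-2-en-1-yl 2-ethenyl-6-methoxy-3,5-bis(methoxymethoxy)-4-(3-methylbut-2-en-1-yl)phenyl ether
Conditions: [Ir(cod)Cl]2 (2 mol %), (Sa,S,S)-O,O'-(1,1'-binaphthyl-2,2'-diyl) N,N-bis(1-phenylethyl)phosphoramidite (4 mol %, pre-activated with n-PrNH2, volatiles removed), K3PO4, THF, 50 °C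
Reagents that add atoms: none
Why: Iridium-catalysed asymmetric allylic etherification, in which the cyclometalated iridium–phosphoramidite complex ionises the carbonate to an η3-cinnamyl complex and the phenoxide attacks the phenyl-bearing terminus anti to the metal, should give the branched ether with C2 set by the ligand-controlled face of the allyl unit, and O1–C2 is unambiguous because O1 is the only free hydroxyl.

**Step 10**
Reactants: 15 (1S)-1-phenylprop-2-en-1-yl 2-ethenyl-6-methoxy-3,5-bis(methoxymethoxy)-4-(3-methylbut-2-en-1-yl)phenyl ether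
Product: 16 (2S)-8-methoxy-5,7-bis(methoxymethoxy)-6-(3-methylbut-2-en-1-yl)-2-phenyl-2H-chromene
Conditions: second-generation Grubbs catalyst (H2IMes)(PCy3)Cl2Ru=CHPh (5 mol %), 1,4-benzoquinone (10 mol %), degassed CH2Cl2 (5 mM), 40 °C, dark
Reagents that add atoms: none
Why: The ruthenium benzylidene exchanges onto the terminal olefin of the 1-phenylallyl ether, the new alkylidene adds across the ortho vinyl group to a ruthenacyclobutane, and cycloreversion expels ethylene and forms C3=C4; this is ring-closing olefin metathesis of the type established for 2-vinylphenyl allyl ethers giving 2H-chromenes. Ring C closes as a six-membered ring by intramolecular diene metathesis between the two vinyl termini (C3 from the allyl unit, C4 from the styrene), the ring enforcing the cis olefin. No stereocentre is formed; C2, set in step 9, is not on the reaction path and should be retained if ruthenium hydride isomerisation is suppressed by the benzoquinone and the chromene is kept cool and dark to avoid electrocyclic ring opening. The selectivity needed is chemoselectivity for the two monosubstituted olefins over the trisubstituted prenyl olefin. It is secured because the prenyl olefin is a poor partner for the bulky carbene and sits meta to the vinyl group, so no unstrained ring can form through it. High dilution and loss of ethylene keep the closure intramolecular and irreversible.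

**Step 11**
Reactants: 16 (2S)-8-methoxy-5,7-bis(methoxymethoxy)-6-(3-methylbut-2-en-1-yl)-2-phenyl-2H-chromene
Product: 17 (2R,3S,4S)-3,4-epoxy-8-methoxy-5,7-bis(methoxymethoxy)-6-(3-methylbut-2-en-1-yl)-2-phenylchromane (epoxide oxygen trans to phenyl)
Conditions: (S,S)-(salen)MnCl [salen = N,N'-bis(3,5-di-tert-butylsalicylidene)cyclohexane-1,2-diamine dianion] (5 mol %), 4-phenylpyridine N-oxide (20 mol %), NaOCl (aq, pH 11.3), CH2Cl2, 0 °C; filtered through basic alumina and used at once
Reagents that add atoms: sodium hypochlorite, [Na+].[O-]Cl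
Why: Jacobsen epoxidation, in which the oxomanganese salen species should oxidise the conjugated cis C3=C4 olefin much faster than the isolated trisubstituted prenyl olefin, and both the chiral catalyst (matched case) and the C2 phenyl group direct oxygen to the face anti to phenyl, which sets C3.

**Step 12**
Reactants: 17 (2R,3S,4S)-3,4-epoxy-8-methoxy-5,7-bis(methoxymethoxy)-6-(3-methylbut-2-en-1-yl)-2-phenylchromane
Product: 20 (2R,3R)-3-hydroxy-8-methoxy-5,7-bis(methoxymethoxy)-6-(3-methylbut-2-en-1-yl)-2-phenylchroman-4-one, via alkoxysulfonium triflate 18 (not isolated), via silyl ether 19 (not isolated)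
Conditions: DMSO (5 equiv), Me3SiOTf (1.1 equiv), CH2Cl2, −78 °C; Et3N, −78 to −20 °C; then citric acid, MeOH, 0 °C
Reagents that add atoms: dimethyl sulfoxide, CS(C)=O
Why: Kornblum-type oxidative epoxide opening, in which silylation activates the epoxide, DMSO attacks the benzylic C4 (cation stabilised by the O1, O5 and O7 donors), and triethylamine converts the alkoxysulfonium salt through its ylide into the C4 ketone with loss of dimethyl sulfide; the C3–O bond is never broken, so the C3 configuration from step 11 is kept, and mild methanolysis removes the silyl group.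

**Step 13**
Reactants: 20 (2R,3R)-3-hydroxy-8-methoxy-5,7-bis(methoxymethoxy)-6-(3-methylbut-2-en-1-yl)-2-phenylchroman-4-one
Product: 21 (2R,3R)-3,5,7-trihydroxy-8-methoxy-6-(3-methylbut-2-en-1-yl)-2-phenylchroman-4-one (target, 2,3-trans)
Conditions: HCl (1 M), MeOH–H2O, 40 °C
Reagents that add atoms: none
Why: Acid-catalysed acetal cleavage of the two aryl MOM ethers under dilute acid that should be too mild to cyclise the prenyl group onto the neighbouring phenols and that does not enolise or ring-open the trans-2,3 hydroxy ketone.

**Compound list**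

1 | 2,4,6-trihydroxybenzaldehyde | O=Cc1c(O)cc(O)cc1O | starting material
2 | 2-hydroxy-4,6-bis(methoxymethoxy)benzaldehyde | O=Cc1c(O)cc(OCOC)cc1OCOC | intermediate
3 | 2-(benzyloxy)-4,6-bis(methoxymethoxy)benzaldehyde | O=Cc1c(OCc2ccccc2)cc(OCOC)cc1OCOC | intermediate
4 | 2-(benzyloxy)-4,6-bis(methoxymethoxy)phenyl formate (not isolated) | O=COc1c(OCc2ccccc2)cc(OCOC)cc1OCOC | intermediate
5 | 2-(benzyloxy)-4,6-bis(methoxymethoxy)phenol | Oc1c(OCc2ccccc2)cc(OCOC)cc1OCOC | intermediate
6 | 1-(benzyloxy)-2-methoxy-3,5-bis(methoxymethoxy)benzene | COc1c(OCc2ccccc2)cc(OCOC)cc1OCOC | intermediate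
7 | prenyl bromide (1-bromo-3-methylbut-2-ene) | CC(C)=CCBr | starting material
8 | [4-(benzyloxy)-3-methoxy-2,6-bis(methoxymethoxy)phenyl]lithium (not isolated) | COCOc1cc(OCc2ccccc2)c(OC)c(OCOC)c1[Li] | intermediate
9 | [4-(benzyloxy)-3-methoxy-2,6-bis(methoxymethoxy)phenyl]copper (not isolated) | COCOc1cc(OCc2ccccc2)c(OC)c(OCOC)c1[Cu] | intermediate
10 | 1-(benzyloxy)-2-methoxy-3,5-bis(methoxymethoxy)-4-(3-methylbut-2-en-1-yl)benzene | COCOc1cc(OCc2ccccc2)c(OC)c(OCOC)c1CC=C(C)C | intermediate
11 | 2-methoxy-3,5-bis(methoxymethoxy)-4-(3-methylbut-2-en-1-yl)phenol | COCOc1cc(O)c(OC)c(OCOC)c1CC=C(C)C | intermediate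
12 | 2-hydroxy-3-methoxy-4,6-bis(methoxymethoxy)-5-(3-methylbut-2-en-1-yl)benzaldehyde | COCOc1c(C=O)c(O)c(OC)c(OCOC)c1CC=C(C)C | intermediate
13 | 2-ethenyl-6-methoxy-3,5-bis(methoxymethoxy)-4-(3-methylbut-2-en-1-yl)phenol | COCOc1c(C=C)c(O)c(OC)c(OCOC)c1CC=C(C)C | intermediate
14 | (E)-cinnamyl methyl carbonate | COC(=O)OC/C=C/c1ccccc1 | starting material
15 | (1S)-1-phenylprop-2-en-1-yl 2-ethenyl-6-methoxy-3,5-bis(methoxymethoxy)-4-(3-methylbut-2-en-1-yl)phenyl ether | COc1c(OCOC)c(CC=C(C)C)c(OCOC)c(C=C)c1O[C@H](c1ccccc1)C=C | intermediate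
16 | (2S)-8-methoxy-5,7-bis(methoxymethoxy)-6-(3-methylbut-2-en-1-yl)-2-phenyl-2H-chromene | COc1c(OCOC)c(CC=C(C)C)c(OCOC)c2c1O[C@H](c1ccccc1)C=C2 | intermediate
17 | (2R,3S,4S)-3,4-epoxy-8-methoxy-5,7-bis(methoxymethoxy)-6-(3-methylbut-2-en-1-yl)-2-phenylchromane | COc1c(OCOC)c(CC=C(C)C)c(OCOC)c2c1O[C@H](c1ccccc1)[C@H]1O[C@H]12 | intermediate
18 | C4 dimethylsulfoniooxy derivative of the 3-O-trimethylsilyl 2,3-trans-chromane-3,4-diol, triflate salt, C4 either configuration (not isolated) | COc1c(OCOC)c(CC=C(C)C)c(OCOC)c2c1O[C@H](c1ccccc1)[C@@H](O[Si](C)(C)C)C2O[S+](C)C.[O-]S(=O)(=O)C(F)(F)F | intermediate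
19 | (2R,3R)-8-methoxy-5,7-bis(methoxymethoxy)-6-(3-methylbut-2-en-1-yl)-2-phenyl-3-(trimethylsilyloxy)chroman-4-one (not isolated) | COc1c(OCOC)c(CC=C(C)C)c(OCOC)c2c1O[C@H](c1ccccc1)[C@@H](O[Si](C)(C)C)C2=O | intermediate
20 | (2R,3R)-3-hydroxy-8-methoxy-5,7-bis(methoxymethoxy)-6-(3-methylbut-2-en-1-yl)-2-phenylchroman-4-one | COc1c(OCOC)c(CC=C(C)C)c(OCOC)c2c1O[C@H](c1ccccc1)[C@@H](O)C2=O | intermediate
21 | (2R,3R)-3,5,7-trihydroxy-8-methoxy-6-(3-methylbut-2-en-1-yl)-2-phenylchroman-4-one | COc1c(O)c(CC=C(C)C)c(O)c2c1O[C@H](c1ccccc1)[C@@H](O)C2=O | target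

**Totals**

Total step count: 13. Longest linear sequence: 13 steps (1 to 21); 7 and 14 are bought.

**Steps most likely to fail**

Step 12. The C4 cation released from the epoxide is stabilised by three oxygen donors, so it may lose the C3 proton or undergo a Meinwald-type hydride shift before DMSO traps it. The silyl triflate may also strip a MOM group, and the amine may open the pyranone ring by β-elimination, which would erode C2. The fallback separates opening from oxidation and sets out from 17. The epoxide is hydrolysed in THF–water with a NaH2PO4 buffer, where water should enter at the benzylic C4 and leave the C3–O bond untouched, to give (2R,3S)-8-methoxy-5,7-bis(methoxymethoxy)-6-(3-methylbut-2-en-1-yl)-2-phenylchromane-3,4-diol F1 as a C4 mixture. The benzylic C4 alcohol is then oxidised selectively with activated MnO2 in CH2Cl2, which should leave the non-benzylic C3 alcohol and the prenyl group alone. This comes back to the route at 20.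

Step 9. The di-ortho-substituted, electron-rich phenoxide may attack the allyliridium complex slowly. Reversible ionisation of the product may then erode branched selectivity and enantiomeric purity, and C-allylation of the ring may compete. The fallback takes the stereocentre from a bought enantiopure alcohol and sets out from 13. A Mitsunobu reaction with (R)-1-phenylprop-2-yn-1-ol (PPh3, diisopropyl azodicarboxylate, toluene, 0 °C) should proceed with inversion and, unlike the allylic alcohol, without allylic transposition, to give (1S)-1-phenylprop-2-yn-1-yl 2-ethenyl-6-methoxy-3,5-bis(methoxymethoxy)-4-(3-methylbut-2-en-1-yl)phenyl ether F2. Semihydrogenation of the terminal alkyne (H2, Pd/CaCO3 poisoned with Pb(OAc)2, quinoline, monitored uptake) then gives the vinyl group. This comes back to the route at 15.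

Step 5. Lithiation may not be fully selective for the position between the two MOM ethers. Metalation next to the benzyloxy group or at the benzylic CH2, followed by Wittig rearrangement, would give regioisomers, and the strongly basic medium of step 6 may move the prenyl double bond into conjugation. The fallback removes the benzyl group before the olefin is present and sets out from 6. Hydrogenolysis (H2, Pd/C, EtOAc) gives 2-methoxy-3,5-bis(methoxymethoxy)phenol F3, and silylation (iPr3SiCl, imidazole, DMF) gives its triisopropylsilyl ether F4. The bulky, non-coordinating silyloxy group should leave only the site between the MOM ethers open to n-BuLi, giving aryllithium F5. Transmetalation with CuBr·SMe2 gives arylcopper F6, and prenyl bromide then gives the prenylated silyl ether F7. Bu4NF in THF frees the phenol. This comes back to the route at 11 and bypasses step 6.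

**Further compounds**

F1 | step 12 | (2R,3S)-8-methoxy-5,7-bis(methoxymethoxy)-6-(3-methylbut-2-en-1-yl)-2-phenylchromane-3,4-diol (C4 mixture) | COc1c(OCOC)c(CC=C(C)C)c(OCOC)c2c1O[C@H](c1ccccc1)[C@@H](O)C2O
F2 | step 9 | (1S)-1-phenylprop-2-yn-1-yl 2-ethenyl-6-methoxy-3,5-bis(methoxymethoxy)-4-(3-methylbut-2-en-1-yl)phenyl ether | COc1c(OCOC)c(CC=C(C)C)c(OCOC)c(C=C)c1O[C@H](c1ccccc1)C#C
F3 | step 5 | 2-methoxy-3,5-bis(methoxymethoxy)phenol | COCOc1cc(O)c(OC)c(OCOC)c1
F4 | step 5 | [2-methoxy-3,5-bis(methoxymethoxy)phenoxy]tri(propan-2-yl)silane | COCOc1cc(O[Si](C(C)C)(C(C)C)C(C)C)c(OC)c(OCOC)c1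
F5 | step 5 | {3-methoxy-2,6-bis(methoxymethoxy)-4-[tri(propan-2-yl)silyloxy]phenyl}lithium | COCOc1cc(O[Si](C(C)C)(C(C)C)C(C)C)c(OC)c(OCOC)c1[Li]
F6 | step 5 | {3-methoxy-2,6-bis(methoxymethoxy)-4-[tri(propan-2-yl)silyloxy]phenyl}copper | COCOc1cc(O[Si](C(C)C)(C(C)C)C(C)C)c(OC)c(OCOC)c1[Cu]
F7 | step 5 | [2-methoxy-3,5-bis(methoxymethoxy)-4-(3-methylbut-2-en-1-yl)phenoxy]tri(propan-2-yl)silane | COCOc1cc(O[Si](C(C)C)(C(C)C)C(C)C)c(OC)c(OCOC)c1CC=C(C)C
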